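(The readings are calculated for an exercise, and the scatter is random.)

Saturday's run gives you one rate constant twice, once from each column, so start there.

| setting | Saturday's | flask |
|---|---|---|
| Z | 10 mM | 10 mM |
| Q | 0.30 mM | 0.20 mM |
| remark | run made earlier |  |
| time |  | 12 min |

- Saturday's (time / min: E / %, Z / %): 0.500: 3.4, 96.6; 1.00: 7.0, 94.0; 1.33: 7.5, 92.3; 2.00: 12.3, 87.9; 2.50: 15.2, 84.5

(readings scatter by 0.5 percentage points)

- the average divides the monomer in chains by the number of chains begun, living and dead together
- the analysis behind the earlier runs scatters by 0.5 percentage points, standard deviation
- the earlier runs do not show the number of chains; that part of a forecast is a guess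
- no earlier run changes the charge of Q; that part of a forecast is a guess

- whether the average number of monomer units in a chain (chains begun, living or dead) reaches 90 by 12 min (yes / no)
- average number of monomer units in a chain (chains begun, living or dead) at 12 min

At 2.50 min in Saturday's run, the fall of Z gives a first-order constant of 0.0674 min⁻¹ and the rise of E gives 0.0659 min⁻¹. These come from different columns, and the E and Z readings together miss the charge by 0.3 percentage points, inside a scatter of 0.5 points. So I trust their mean, 0.0667 min⁻¹, as a reading.

Carrying it to the new flask is where two ways part, and no earlier run can tell which one cheats, since none changes Q. With the constant proportional to Q, I get 0.0444 min⁻¹, so I reckon on 41.3 % of the Z in E at 12 min. With a square root, I get 48.0 %.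

What turns either share into a length is the length per Q, the Z charged over the Q charged (the monomer-to-initiator ratio), 50.0. If each Q begins one chain, the average is this number times the share of Z in E. That gives 20.7 or 24.0, which lie 3.31 apart. Reaching 90 on those terms needs 180 % of the Z charged, more than the charge itself.

The forecast says no and 21, and it calls the way to 90 “very inefficient initiation, which seems unlikely but is not excluded”.

The flask answers no, with an average of 23.2 at 12.0 min.

    2 Q → L (k = 4.29 L mol⁻¹ s⁻¹)
    Q → J (k = 8.29 × 10⁻⁴ s⁻¹)
    Z + Q → X + E (k = 2.75 L mol⁻¹ s⁻¹)
    Z + X → E + X, rate k4*[X]*[Z] (k = 4.30 L mol⁻¹ s⁻¹)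

In the flask at that time E holds 43.6 % of the Z charged, and X stands at 94.1 % of the Q charged. The length per Q times that share of E gives 21.8. In the neighbour flask with 0.50 mM of Q and the same time, the length per Q is 20.0 and E holds 74.6 %, which gives 14.9. That neighbour's chains average 16.6.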